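**Retrosynthetic overview**

- 12 ⇐ 11 ⇐ 10: the last two steps only remove spectators, five ring bromines by hydrogenolysis and two O-methyl groups with BBr3.
- 10 ⇐ 8: the diaryl ether bond between the oxygen on position 1 of ring A and carbon 1 of ring B is cut. Forward, anodic O–C coupling of the symmetrical hexabromo bis-phenol 8 with zinc reduction in the same pot closes the 20-membered ring, the only ring made in the route (both benzene rings are bought).
- 8 ⇐ 7 ⇐ 6 ⇐ 5 ⇐ 2 + two molecules of 3: exhaustive bromination, one O-demethylation per ring, hydrogenation, and a double Wittig of 3,5-dimethoxybenzaldehyde onto a twelve-carbon bis-ylide, which sets the 14-carbon chain.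
- Feature the strategy rests on (ring A: position 1 ether oxygen, position 3 hydroxyl, position 5 chain; ring B: position 1 aryloxy, positions 2 and 4 hydroxyl, position 6 chain): both rings are 5-alkylresorcinol rings on the ends of one (CH2)14 chain, joined only by the ether from the ring A position 1 oxygen to ring B position 1, which lies between the chain carbon and the oxygenated position 2 and para to the oxygenated position 4, the pattern an O–C oxidative phenol coupling inside a symmetrical 1,14-diaryltetradecane would leave.

Key step: step 6

Remark on the chemistry: the target has no stereocentre. The alkene geometry of 5 (drawn Z,Z, the isomer expected to prevail) and the transient sp3 centre of 9 (racemic) are both erased later in the route.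

**Route**

Step 1
Reactants: 1 1,12-dibromododecane
Product: 2 dodecane-1,12-diylbis(triphenylphosphonium) dibromide
Conditions: PPh3 (2.2 equiv), MeCN, reflux
Reagents that add atoms: triphenylphosphine, c1ccccc1P(c1ccccc1)c1ccccc1
Why: Double SN2 quaternisation of triphenylphosphine by the primary dibromide should give the bis-phosphonium salt, which can be crystallised free of mono-salt.

Step 2
Reactants: 2 dodecane-1,12-diylbis(triphenylphosphonium) dibromide; 3 3,5-dimethoxybenzaldehyde (2.1 equiv)
Product: 5 1,14-bis(3,5-dimethoxyphenyl)tetradeca-1,13-diene (expected mainly 1Z,13Z), via the bis-ylide 4 (not isolated)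
Conditions: KOtBu (2.2 equiv), THF, 0 °C; then 3, 0 °C to rt
Reagents that add atoms: none
Why: Double Wittig olefination, in which the non-stabilised bis-ylide 4 adds to two molecules of the non-enolisable aldehyde and each oxaphosphetane collapses to a styrenyl double bond, the alkene geometry being irrelevant because step 3 saturates both.

Step 3
Reactants: 5 1,14-bis(3,5-dimethoxyphenyl)tetradeca-1,13-diene
Product: 6 1,14-bis(3,5-dimethoxyphenyl)tetradecane
Conditions: H2 (1 atm), 10% Pd/C, EtOAc, rt
Reagents that add atoms: none
Why: Heterogeneous catalytic hydrogenation of the two disubstituted styrenyl double bonds is fast at 1 atm and leaves the arene rings and the aryl methyl ethers untouched.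

Step 4
Reactants: 6 1,14-bis(3,5-dimethoxyphenyl)tetradecane
Product: 7 1,14-bis(3-hydroxy-5-methoxyphenyl)tetradecane
Conditions: NaSEt (6 equiv), DMF, 150 °C; aq. HCl work-up
Reagents that add atoms: none
Why: Nucleophilic (SN2) O-demethylation by ethanethiolate should remove one methyl group per ring and then stop, because the aryloxide formed makes the second methoxy group of the same ring a far poorer leaving group, while the two rings react independently across the (CH2)14 chain.

Step 5
Reactants: 7 1,14-bis(3-hydroxy-5-methoxyphenyl)tetradecane
Product: 8 1,14-bis(2,4,6-tribromo-3-hydroxy-5-methoxyphenyl)tetradecane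
Conditions: Br2 (6.6 equiv), AcOH–CH2Cl2, 0 °C to rt, dark; aq. NaHSO3
Reagents that add atoms: bromine, BrBr
Why: Electrophilic aromatic bromination, in which each ring has exactly three free positions and all three are ortho or para to both the hydroxyl and the methoxy group, so bromine should fill them all, and the NaHSO3 wash returns any over-brominated bromodienone to the phenol.

Step 6
Reactants: 8 1,14-bis(2,4,6-tribromo-3-hydroxy-5-methoxyphenyl)tetradecane
Product: 10 pentabromo macrocyclic diaryl ether (hydroxyl on ring B position 2 free), via the macrocyclic aryloxy-bromocyclohexadienone 9 (not isolated)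
Conditions: glassy-carbon anode, Pt cathode, undivided cell, constant current (about 2 F/mol), LiClO4, MeOH–CH2Cl2 (4:1), 1 mM, 0 °C; then Zn dust, AcOH, 0 °C to rt
Reagents that add atoms: none
Why: Two-electron anodic oxidation of one acidic tribromophenol unit (as its phenolate) should give a phenoxonium ion, or the equivalent phenoxyl radical pair, and the hydroxyl oxygen of the other ring adds to the bromine-bearing carbon between the carbonyl and the chain to give the 6-aryloxy-6-bromocyclohexa-2,4-dienone 9; zinc then passes two electrons into the C–Br bond alpha to the carbonyl, bromide leaves and the zinc phenolate is protonated to the phenol on ring B position 2 of 10. The closest known reaction type is the anodic or Tl(NO3)3 (trivalent thallium) oxidation of ortho,ortho'-dibromophenols to aryloxy dienones followed by zinc reduction to diaryl ethers, which has been used to close macrocyclic diaryl ethers. The 20-membered ring is closed end to end across the (CH2)14 tether by intramolecular O-attack on the oxidised ring, a strain-free macrocyclisation that is favoured over oligomerisation by the 1 mM dilution. No stereocentre is kept, since the sp3 carbon of 9 forms as a racemate and is flattened again by the zinc step. The step needs O–C and not C–C coupling, and attack at a carbon next to the chain: bromine on all ortho and para positions leaves no C–H site for C–C coupling and makes each attacked carbon reducible back to an arene, the symmetry of 8 makes the choice of oxidised ring irrelevant, and attack at the para carbon (also next to the chain) would give an isomeric ether that converges on 12 after steps 7 and 8, so that only the carbon between the two oxygens is an unproductive site. Electrolysis is stopped near 2 F/mol and zinc is added at once in the cold so that 9 is reduced before methanol can exchange its bromine.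

Step 7
Reactants: 10 pentabromo macrocyclic diaryl ether
Product: 11 macrocyclic diaryl ether dimethyl ether (methoxy on ring A position 3 and ring B position 4, hydroxyl on ring B position 2)
Conditions: H2 (1 atm), 10% Pd/C, Et3N (10 equiv), EtOAc–MeOH, rt
Reagents that add atoms: none
Why: Pd-catalysed hydrogenolysis of aryl C–Br bonds with Et3N as HBr scavenger should remove all five bromines, while the diaryl ether, the methyl ethers and the saturated chain are inert under these conditions.

Step 8
Reactants: 11 macrocyclic diaryl ether dimethyl ether
Product: 12 target macrocyclic diaryl ether triphenol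
Conditions: BBr3 (6 equiv), CH2Cl2, −78 °C to rt; then H2O
Reagents that add atoms: none
Why: Lewis-acid O-demethylation with BBr3 (aryloxyborane formation and bromide attack on the methyl carbon) should cleave both aryl methyl ethers, whereas the diaryl ether offers no sp3 carbon to bromide and survives.

**Compound list**

1 | 1,12-dibromododecane | BrCCCCCCCCCCCCBr | starting material
2 | dodecane-1,12-diylbis(triphenylphosphonium) dibromide | [Br-].[Br-].c1ccccc1[P+](c1ccccc1)(c1ccccc1)CCCCCCCCCCCC[P+](c1ccccc1)(c1ccccc1)c1ccccc1 | intermediate
3 | 3,5-dimethoxybenzaldehyde | COc1cc(C=O)cc(OC)c1 | starting material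
4 | dodecane-1,12-diylidenebis(triphenylphosphorane), the bis-ylide | c1ccccc1P(c1ccccc1)(c1ccccc1)=CCCCCCCCCCCC=P(c1ccccc1)(c1ccccc1)c1ccccc1 | intermediate
5 | 1,14-bis(3,5-dimethoxyphenyl)tetradeca-1,13-diene, drawn as the 1Z,13Z isomer (alkene isomers carried on together) | COc1cc(OC)cc(/C=C\CCCCCCCCCC/C=C\c2cc(OC)cc(OC)c2)c1 | intermediate
6 | 1,14-bis(3,5-dimethoxyphenyl)tetradecane | COc1cc(OC)cc(CCCCCCCCCCCCCCc2cc(OC)cc(OC)c2)c1 | intermediate
7 | 1,14-bis(3-hydroxy-5-methoxyphenyl)tetradecane | COc1cc(O)cc(CCCCCCCCCCCCCCc2cc(O)cc(OC)c2)c1 | intermediate
8 | 1,14-bis(2,4,6-tribromo-3-hydroxy-5-methoxyphenyl)tetradecane | COc1c(Br)c(O)c(Br)c(CCCCCCCCCCCCCCc2c(Br)c(O)c(Br)c(OC)c2Br)c1Br | intermediate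
9 | macrocyclic bromodienone (racemic): ring A is a 2,4,6-tribromo-3-methoxy-5-alkylphenyl ether whose oxygen is bonded to the sp3 carbon at ring B position 1 (also bearing Br) of a cyclohexa-2,4-dienone with C=O at ring B position 2, Br at positions 3 and 5, OMe at position 4 and the (CH2)14 chain from ring B position 6 to ring A position 5 | COc1c(Br)c2c(Br)c(c1Br)OC1(Br)C(=O)C(Br)=C(OC)C(Br)=C1CCCCCCCCCCCCCC2 | intermediate
10 | pentabromo macrocyclic diaryl ether: ring A with the ether oxygen at position 1, Br at positions 2, 4 and 6, OMe at position 3, chain at position 5; ring B with O-aryl at position 1, OH at position 2, Br at positions 3 and 5, OMe at position 4, chain at position 6; ring A position 5 and ring B position 6 joined by (CH2)14 | COc1c(Br)c2c(Br)c(c1Br)Oc1c(O)c(Br)c(OC)c(Br)c1CCCCCCCCCCCCCC2 | intermediate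
11 | debrominated macrocycle: ring A with the ether oxygen at position 1, OMe at position 3, chain at position 5; ring B with O-aryl at position 1, OH at position 2, OMe at position 4, chain at position 6 | COc1cc2cc(c1)Oc1c(O)cc(OC)cc1CCCCCCCCCCCCCC2 | intermediate
12 | target: 20-membered diaryl ether with OH at ring A position 3 and at ring B positions 2 and 4, and a (CH2)14 chain from ring A position 5 to ring B position 6 | Oc1cc2cc(c1)Oc1c(O)cc(O)cc1CCCCCCCCCCCCCC2 | target

**Step count**

Total steps: 8. Longest linear sequence: 8 steps (1 to 12).

**Steps most likely to fail**

1. Step 6. Three processes may go wrong.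
   - Methanol may capture the oxidised ring, or replace the bromine of 9 by solvolysis before zinc is added, so that a methoxy group survives the reduction.
   - The ring A oxygen may add at the carbon between the two oxygens of ring B and give a 22-membered isomer.
   - Intermolecular O–C coupling may give oligomers.

   A 20-membered closure and a phenol that is also brominated at the para position both lie outside what this oxidation has been used for.

   Fallback: the ether bond is made first between two monomers and the macrocycle is closed through the chain. It sets out from 3. NBS in MeCN should brominate 3 next to the formyl group to give 2-bromo-3,5-dimethoxybenzaldehyde F1. A second portion of 3 is mono-demethylated with NaSEt in DMF to 3-hydroxy-5-methoxybenzaldehyde F2. Ullmann coupling of F1 with F2 (CuO, K2CO3, pyridine, reflux) should give the diaryl ether dialdehyde F3. A double Wittig macrocyclisation of F3 with the bis-ylide 4 (from 2, KOtBu, THF, high dilution), a known if modest way to large cyclophanes, should give the macrocyclic diene F4. Hydrogenation (H2, Pd/C) should give the trimethyl ether F5. BBr3 then cleaves the three methyl ethers and the route is rejoined at 12.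

2. Step 7. Hydrogenolysis may stop short: all five C–Br bonds are flanked on both sides, and bromide or ammonium salts may poison the catalyst, leaving partly brominated macrocycles that are hard to separate.

   Fallback: the order of the last two operations is inverted, and the bromines are removed from water-soluble phenolates by a dissolving-metal reduction instead of over a Pd surface. It sets out from 10. BBr3 in CH2Cl2 should give the pentabromo triphenol F6. Ni–Al alloy (Raney type) in aqueous NaOH with MeOH as cosolvent, a standard dehalogenation of polyhalophenols, should then strip the five bromines and give 12 directly.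

3. Step 4. The demethylation may not stop at exactly one methyl group per ring on both rings. Under- or over-reaction would give a set of phenols that are hard to separate on a dimer linked by a 14-carbon chain.

   Fallback: the single free hydroxyl of each ring is set at the monomer stage, where by-products are removed easily, and carried as a benzyl ether. It sets out from 3, which is mono-demethylated to 3-hydroxy-5-methoxybenzaldehyde F2 as in the first fallback. BnBr and K2CO3 in DMF should give 3-(benzyloxy)-5-methoxybenzaldehyde F7. A double Wittig of F7 with the bis-ylide 4 should give the bis-benzyl ether diene F8. Hydrogenation over Pd/C should saturate both double bonds and cleave both benzyl ethers in one operation, rejoining the route at 7.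

Further compounds
F1 | step 6 | 2-bromo-3,5-dimethoxybenzaldehyde | COc1cc(OC)c(Br)c(C=O)c1
F2 | step 6 | 3-hydroxy-5-methoxybenzaldehyde | COc1cc(O)cc(C=O)c1
F3 | step 6 | 2-(3-formyl-5-methoxyphenoxy)-3,5-dimethoxybenzaldehyde | COc1cc(C=O)cc(Oc2c(C=O)cc(OC)cc2OC)c1
F4 | step 6 | macrocyclic diene trimethyl ether (mixture of alkene isomers) | COc1cc2cc(c1)Oc1c(OC)cc(OC)cc1C=CCCCCCCCCCCC=C2
F5 | step 6 | saturated macrocyclic diaryl ether trimethyl ether | COc1cc2cc(c1)Oc1c(OC)cc(OC)cc1CCCCCCCCCCCCCC2
F6 | step 7 | pentabromo macrocyclic diaryl ether triphenol | Oc1c(Br)c2c(Br)c(c1Br)Oc1c(O)c(Br)c(O)c(Br)c1CCCCCCCCCCCCCC2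
F7 | step 4 | 3-(benzyloxy)-5-methoxybenzaldehyde | COc1cc(OCc2ccccc2)cc(C=O)c1
F8 | step 4 | 1,14-bis[3-(benzyloxy)-5-methoxyphenyl]tetradeca-1,13-diene (mixture of alkene isomers) | COc1cc(OCc2ccccc2)cc(C=CCCCCCCCCCCC=Cc2cc(OC)cc(OCc3ccccc3)c2)c1
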